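**Plan**

- Retrosynthetic cuts, in order: the C8–O acyl bond, the C3–C4 epoxide, the C4–C15 methyl bond (back to a C4 ketone), the ring bond C7–C8 of the seven-membered ring B, then the arm bonds C1–C10 and C5–C6 on the five-membered ring A.
- Enabling feature: C7 carries an isopropyl group directly beside the oxygenated C8 in ring B. This is the retron of a carbonyl-ene reaction between a C8 aldehyde and a prenyl group (C6–C7=C11) on C5 of ring A.
- Forward: ring A is bought as (S)-4-silyloxycyclopentenone and both arms are attached in one conjugate addition–alkylation. The C10 arm is taken to the aldehyde, ring B is closed by the ene reaction, and hydrogenation, C8 inversion/esterification, C3=C4 methyl-alkene formation and epoxidation follow.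
- Stereochemistry: C1 and C5 from the silyloxy stereocentre (anti addition, anti alkylation); C10 from a Sharpless epoxidation (D-(−)-diethyl tartrate) and hydride opening; C7 from the ene transition state; C8 from oxidation and hindered-hydride reduction; C3/C4 from face-selective epoxidation.

Key step: step 11

Remark: guaiane numbering is used throughout (C1/C5 ring fusion, C2–C4 in ring A, C6–C10 in ring B, C14 on C10, C15 on C4, C11–C13 on C7; "15-nor" means C15 is absent), α/β refer to the bicycle drawn with H-1 α, and (S)-4-(tert-butyldimethylsilyloxy)cyclopent-2-en-1-one and 3,4-dimethoxybenzoyl chloride are taken as purchased.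

**Route**

Step 1
Reactants: 1 but-2-yn-1-ol
Product: 2 tert-butyl(but-2-yn-1-yloxy)dimethylsilane
Conditions: t-BuMe2SiCl, imidazole, DMF, rt
Reagents that add atoms: tert-butyldimethylsilyl chloride, CC(C)(C)[Si](C)(C)Cl
Why: Imidazole-promoted silylation of the primary propargylic alcohol gives an ether that tolerates the organometallic steps ahead; no stereocentre is formed.

Step 2
Reactants: 2 tert-butyl(but-2-yn-1-yloxy)dimethylsilane
Product: 4 (E)-tert-butyl[(3-iodobut-2-en-1-yl)oxy]dimethylsilane, via alkenylzirconocene chloride 3 (not isolated)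
Conditions: Cp2Zr(H)Cl (1.5 equiv), THF, 50 °C; then I2, 0 °C
Reagents that add atoms: iodine, II
Why: Hydrozirconation adds Zr–H syn across the alkyne and, under equilibration with excess Cp2Zr(H)Cl, should place zirconium on the less hindered methyl-bearing carbon; iodinolysis with retention then gives the (E)-iodide.

Step 3
Reactants: 4 (E)-tert-butyl[(3-iodobut-2-en-1-yl)oxy]dimethylsilane, 5 (S)-4-(tert-butyldimethylsilyloxy)cyclopent-2-en-1-one, 6 1-bromo-3-methylbut-2-ene (prenyl bromide)
Product: 10 (2S,3R,4S)-4-(tert-butyldimethylsilyloxy)-3-[(E)-4-(tert-butyldimethylsilyloxy)but-2-en-2-yl]-2-(3-methylbut-2-en-1-yl)cyclopentan-1-one, via alkenyllithium 7 (not isolated), via lithium alkenyldimethylzincate 8 (not isolated), via zincate enolate 9 (not isolated)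
Conditions: t-BuLi (2 equiv), Et2O, −78 °C; Me2Zn, THF, −78 °C; 5, −78 °C; then HMPA, 6 (5 equiv), −78 → −40 °C
Reagents that add atoms: 1-bromo-3-methylbut-2-ene (6), CC(C)=CCBr
Why: Three-component conjugate addition–enolate alkylation: the alkenyl group, passed from lithium to a mixed zincate, adds anti to the silyloxy group (setting C1), and the zinc enolate is alkylated at the primary carbon of the allylic bromide anti to the new substituent (setting C5), so the all-trans ketone is expected.

Step 4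
Reactants: 10 (2S,3R,4S)-4-(tert-butyldimethylsilyloxy)-3-[(E)-4-(tert-butyldimethylsilyloxy)but-2-en-2-yl]-2-(3-methylbut-2-en-1-yl)cyclopentan-1-one
Product: 11 (4R,5S)-4-[(E)-4-hydroxybut-2-en-2-yl]-5-(3-methylbut-2-en-1-yl)cyclopent-2-en-1-one
Conditions: AcOH/H2O/THF (6:3:1), 60 °C
Reagents that add atoms: none
Why: Acid-mediated desilylation and β-elimination of the ring oxygen through the enol should give the enone and free the primary allylic alcohol; acid is chosen because the doubly allylic C1–H next to the enone would invite double-bond migration under base, and C1 and C5 are untouched.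

Step 5
Reactants: 11 (4R,5S)-4-[(E)-4-hydroxybut-2-en-2-yl]-5-(3-methylbut-2-en-1-yl)cyclopent-2-en-1-one
Product: 12 (2S,3R)-3-[(E)-4-hydroxybut-2-en-2-yl]-2-(3-methylbut-2-en-1-yl)cyclopentan-1-one
Conditions: H2 (1 atm), RhCl(PPh3)3 (cat.), benzene, rt
Reagents that add atoms: none
Why: Homogeneous hydrogenation with RhCl(PPh3)3 reduces the cis-disubstituted enone alkene and should leave the two trisubstituted alkenes alone; no stereocentre is formed.

Step 6
Reactants: 12 (2S,3R)-3-[(E)-4-hydroxybut-2-en-2-yl]-2-(3-methylbut-2-en-1-yl)cyclopentan-1-one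
Product: 13 (1R,2S,3R)-3-[(E)-4-hydroxybut-2-en-2-yl]-2-(3-methylbut-2-en-1-yl)cyclopentan-1-ol
Conditions: LiBH(s-Bu)3 (2.5 equiv), THF, −78 °C
Reagents that add atoms: none
Why: Hindered-hydride reduction of a 2,3-trans-disubstituted cyclopentanone: the reagent attacks anti to the α-prenyl group and should give the single alcohol cis to it (C4, later oxidised again), the free primary alcohol only consuming hydride.

Step 7
Reactants: 13 (1R,2S,3R)-3-[(E)-4-hydroxybut-2-en-2-yl]-2-(3-methylbut-2-en-1-yl)cyclopentan-1-ol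
Product: 14 (1R,2S,3R)-3-[(2R,3R)-3-(hydroxymethyl)-2-methyloxiran-2-yl]-2-(3-methylbut-2-en-1-yl)cyclopentan-1-ol
Conditions: Ti(OiPr)4 (0.2 equiv), D-(−)-diethyl tartrate (0.25 equiv), t-BuOOH, 4 Å sieves, CH2Cl2, −20 °C
Reagents that add atoms: tert-butyl hydroperoxide, CC(C)(C)OO
Why: Sharpless asymmetric epoxidation of the (E)-trisubstituted allylic alcohol; D-(−)-diethyl tartrate should give the (2R,3R)-epoxy alcohol as with geraniol-type substrates, fixing the C10 oxygen under reagent control, while the isolated prenyl alkene does not react.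

Step 8
Reactants: 14 (1R,2S,3R)-3-[(2R,3R)-3-(hydroxymethyl)-2-methyloxiran-2-yl]-2-(3-methylbut-2-en-1-yl)cyclopentan-1-ol
Product: 15 (3S)-3-[(1R,2S,3R)-3-hydroxy-2-(3-methylbut-2-en-1-yl)cyclopentyl]butane-1,3-diol
Conditions: NaAlH2(OCH2CH2OMe)2, THF, 0 °C → rt
Reagents that add atoms: none
Why: Regioselective reductive opening of a 2,3-epoxy alcohol: the alkoxyaluminium hydride at the primary oxygen delivers hydride internally to C9, so the C10–O bond keeps its configuration and the 1,3-diol results.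

Step 9
Reactants: 15 (3S)-3-[(1R,2S,3R)-3-hydroxy-2-(3-methylbut-2-en-1-yl)cyclopentyl]butane-1,3-diol
Product: 16 (3S)-1,3-bis(triethylsilyloxy)-3-[(1R,2S,3R)-2-(3-methylbut-2-en-1-yl)-3-(triethylsilyloxy)cyclopentyl]butane
Conditions: Et3SiOTf (3.6 equiv), 2,6-lutidine, CH2Cl2, −78 → 0 °C
Reagents that add atoms: triethylsilyl trifluoromethanesulfonate, CC[Si](CC)(CC)OS(=O)(=O)C(F)(F)F
Why: Silyl triflate silylation protects the primary, secondary and tertiary hydroxyls in one operation; no stereocentre changes.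

Step 10
Reactants: 16 (3S)-1,3-bis(triethylsilyloxy)-3-[(1R,2S,3R)-2-(3-methylbut-2-en-1-yl)-3-(triethylsilyloxy)cyclopentyl]butane
Product: 18 (3S)-3-[(1R,2S,3R)-2-(3-methylbut-2-en-1-yl)-3-(triethylsilyloxy)cyclopentyl]-3-(triethylsilyloxy)butanal, via alkoxysulfonium chloride 17 (not isolated)
Conditions: (COCl)2, DMSO, CH2Cl2, −78 °C; 16, −78 → −40 °C; Et3N, −78 °C → rt
Reagents that add atoms: none
Why: Swern oxidation of a primary triethylsilyl ether: the activated sulfoxide exchanges only the unhindered primary silyl ether, whose alkoxysulfonium salt collapses to the aldehyde on addition of base, while the secondary and tertiary silyl ethers should persist.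

Step 11
Reactants: 18 (3S)-3-[(1R,2S,3R)-2-(3-methylbut-2-en-1-yl)-3-(triethylsilyloxy)cyclopentyl]-3-(triethylsilyloxy)butanal
Product: 19 4α,10β-bis(triethylsilyloxy)-15-nor-1αH,5βH,7αH-guai-11-en-8α-ol
Conditions: Me2AlCl (2 equiv), CH2Cl2, −78 → −20 °C
Reagents that add atoms: none
Why: Me2AlCl binds the C8 aldehyde, C7 of the trisubstituted alkene attacks the carbonyl carbon while an allylic methyl hydrogen passes to oxygen in a concerted, cation-like six-centre process (Lewis acid-promoted type 1 carbonyl-ene cyclisation of the citronellal kind), and the aluminium alkoxide formed loses methane, which removes the proton source for Prins side paths. Ring B closes by C7–C8 bond formation in the 7-exo mode with respect to the alkene, charge developing at the tertiary C11, so no eight-membered alternative should compete. C7 is set by the alkene face presented in a chair-like transition state in which ring A spans two equatorial sites, the C10 methyl is equatorial and the C10 silyloxy group axial, so that the emerging isopropenyl group lies equatorial (β). C8 follows from the aluminium-bound oxygen also lying equatorial, giving the 7,8-trans (8α) alcohol as in isopulegol formation. The step needs ring closure over oligomerisation and face control at C7 only, since C8 is reset in steps 13 and 14; the trans arrangement of the two arms on ring A and the quaternary C10 (gem-disubstitution) hold the termini together, and the C4 silyl ether is a spectator.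

Step 12
Reactants: 19 4α,10β-bis(triethylsilyloxy)-15-nor-1αH,5βH,7αH-guai-11-en-8α-ol
Product: 20 4α,10β-bis(triethylsilyloxy)-15-nor-1αH,5βH,7αH-guaian-8α-ol
Conditions: H2 (1 atm), PtO2, EtOAc, rt
Reagents that add atoms: none
Why: Heterogeneous hydrogenation of the 1,1-disubstituted alkene over platinum, chosen over palladium to avoid migration of the double bond towards C7; C11 carries two methyl groups, so no stereocentre is formed.

Step 13
Reactants: 20 4α,10β-bis(triethylsilyloxy)-15-nor-1αH,5βH,7αH-guaian-8α-ol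
Product: 21 4α,10β-bis(triethylsilyloxy)-15-nor-1αH,5βH,7αH-guaian-8-one
Conditions: Dess–Martin periodinane, NaHCO3, CH2Cl2, rt
Reagents that add atoms: none
Why: Dess–Martin oxidation under buffered conditions that should not epimerise C7 converts the secondary alcohol into the ketone and erases the C8 configuration.

Step 14
Reactants: 21 4α,10β-bis(triethylsilyloxy)-15-nor-1αH,5βH,7αH-guaian-8-one
Product: 22 4α,10β-bis(triethylsilyloxy)-15-nor-1αH,5βH,7αH-guaian-8β-ol
Conditions: LiBH(s-Bu)3, THF, −78 °C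
Reagents that add atoms: none
Why: Hindered-hydride reduction: the reagent should approach the cycloheptanone on the α-face along the equatorial trajectory, away from the 10β-silyloxy group that lies 1,3 to C8, giving the 8β-alcohol cis to the isopropyl group, the usual outcome for 2-alkylcycloalkanones.

Step 15
Reactants: 22 4α,10β-bis(triethylsilyloxy)-15-nor-1αH,5βH,7αH-guaian-8β-ol, 23 3,4-dimethoxybenzoyl chloride
Product: 24 4α,10β-bis(triethylsilyloxy)-15-nor-1αH,5βH,7αH-guaian-8β-yl 3,4-dimethoxybenzoate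
Conditions: 23 (3 equiv), DMAP, pyridine, 60 °C
Reagents that add atoms: 3,4-dimethoxybenzoyl chloride (23), COc1ccc(C(Cl)=O)cc1OC
Why: DMAP-catalysed acylation through the acylpyridinium ion esterifies the hindered secondary alcohol with retention at C8; the tertiary oxygen is silylated and cannot compete.

Step 16
Reactants: 24 4α,10β-bis(triethylsilyloxy)-15-nor-1αH,5βH,7αH-guaian-8β-yl 3,4-dimethoxybenzoate
Product: 25 4α-hydroxy-10β-(triethylsilyloxy)-15-nor-1αH,5βH,7αH-guaian-8β-yl 3,4-dimethoxybenzoate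
Conditions: PPTS (cat.), MeOH/CH2Cl2 (1:1), 0 °C
Reagents that add atoms: none
Why: Acid-catalysed methanolysis should remove the secondary triethylsilyl ether much faster than the tertiary one on the quaternary C10, and the aryl ester is inert to PPTS.

Step 17
Reactants: 25 4α-hydroxy-10β-(triethylsilyloxy)-15-nor-1αH,5βH,7αH-guaian-8β-yl 3,4-dimethoxybenzoate
Product: 26 4-oxo-10β-(triethylsilyloxy)-15-nor-1αH,5βH,7αH-guaian-8β-yl 3,4-dimethoxybenzoate
Conditions: Dess–Martin periodinane, NaHCO3, CH2Cl2, rt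
Reagents that add atoms: none
Why: Dess–Martin oxidation gives the cyclopentanone under buffered conditions that should not epimerise the ring-fusion carbon C5.

Step 18
Reactants: 26 4-oxo-10β-(triethylsilyloxy)-15-nor-1αH,5βH,7αH-guaian-8β-yl 3,4-dimethoxybenzoate
Product: 28 10β-(triethylsilyloxy)-4-(trifluoromethylsulfonyloxy)-15-nor-1αH,5βH,7αH-guai-3-en-8β-yl 3,4-dimethoxybenzoate, via potassium enolate 27 (not isolated)
Conditions: KN(SiMe3)2, THF, −78 °C; then PhNTf2, −78 → 0 °C
Reagents that add atoms: N-phenylbis(trifluoromethanesulfonimide), O=S(=O)(N(c1ccccc1)S(=O)(=O)C(F)(F)F)C(F)(F)F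
Why: Kinetic enolisation with the bulky amide base removes a proton from the C3 methylene in preference to the ring-fusion methine C5, and O-sulfonylation of the enolate gives the C3=C4 enol triflate; the ester has no α-hydrogen.

Step 19
Reactants: 28 10β-(triethylsilyloxy)-4-(trifluoromethylsulfonyloxy)-15-nor-1αH,5βH,7αH-guai-3-en-8β-yl 3,4-dimethoxybenzoate
Product: 29 10β-(triethylsilyloxy)-1αH,5βH,7αH-guai-3-en-8β-yl 3,4-dimethoxybenzoate
Conditions: MeZnCl, Pd(PPh3)4 (cat.), THF, 50 °C
Reagents that add atoms: methylzinc chloride, C[Zn]Cl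
Why: Negishi cross-coupling: oxidative addition of the enol triflate to zerovalent palladium, transmetalation from MeZnCl and reductive elimination install the C4 methyl group, with ester and silyl ether tolerated.

Step 20
Reactants: 29 10β-(triethylsilyloxy)-1αH,5βH,7αH-guai-3-en-8β-yl 3,4-dimethoxybenzoate
Product: 30 3α,4α-epoxy-10β-(triethylsilyloxy)-1αH,5βH,7αH-guaian-8β-yl 3,4-dimethoxybenzoate
Conditions: mCPBA, NaHCO3, CH2Cl2, 0 °C
Reagents that add atoms: 3-chloroperoxybenzoic acid, O=C(OO)c1cccc(Cl)c1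
Why: Prilezhaev epoxidation of the only alkene; the peracid should attack the α-face, because the β-face of the cyclopentene is flanked by the pseudo-axial H-5 and H-2β bonds (torsional bias) and by the 10β-triethylsilyloxy group lying syn to H-5, so C3 and C4 are set together as the 3α,4α-epoxide.

Step 21
Reactants: 30 3α,4α-epoxy-10β-(triethylsilyloxy)-1αH,5βH,7αH-guaian-8β-yl 3,4-dimethoxybenzoate
Product: 31 3α,4α-epoxy-10β-hydroxy-1αH,5βH,7αH-guaian-8β-yl 3,4-dimethoxybenzoate (CNP0304846.1)
Conditions: Bu4NF, AcOH, THF, 0 °C → rt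
Reagents that add atoms: none
Why: Fluoride-mediated desilylation of the tertiary triethylsilyl ether, buffered with acetic acid so that neither the ester nor the trisubstituted epoxide should be touched.

**Compound list**

1 | but-2-yn-1-ol | CC#CCO | starting material
2 | tert-butyl(but-2-yn-1-yloxy)dimethylsilane | CC#CCO[Si](C)(C)C(C)(C)C | intermediate
3 | (E)-[4-(tert-butyldimethylsilyloxy)but-2-en-2-yl]bis(cyclopentadienyl)zirconium chloride | C/C([Zr](Cl)(C1C=CC=C1)C1C=CC=C1)=C\CO[Si](C)(C)C(C)(C)C | intermediate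
4 | (E)-tert-butyl[(3-iodobut-2-en-1-yl)oxy]dimethylsilane | C/C(I)=C\CO[Si](C)(C)C(C)(C)C | intermediate
5 | (S)-4-(tert-butyldimethylsilyloxy)cyclopent-2-en-1-one | O=C1C=C[C@@H](O[Si](C)(C)C(C)(C)C)C1 | starting material
6 | 1-bromo-3-methylbut-2-ene (prenyl bromide) | CC(C)=CCBr | starting material
7 | alkenyllithium from 4 (lithium in place of iodine, double-bond geometry retained) | C/C([Li])=C\CO[Si](C)(C)C(C)(C)C | intermediate
8 | lithium [4-(tert-butyldimethylsilyloxy)but-2-en-2-yl]dimethylzincate (geometry retained) | [Li+].C/C([Zn-](C)C)=C\CO[Si](C)(C)C(C)(C)C | intermediate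
9 | lithium dimethylzincate enolate formed by conjugate addition of 8 to 5 (enolate across C4–C5, guaiane numbering) | [Li+].CC(C)(C)[Si](C)(C)OC/C=C(\C)[C@@H]1[C@@H](O[Si](C)(C)C(C)(C)C)CC(O[Zn-](C)C)=C1 | intermediate
10 | (2S,3R,4S)-4-(tert-butyldimethylsilyloxy)-3-[(E)-4-(tert-butyldimethylsilyloxy)but-2-en-2-yl]-2-(3-methylbut-2-en-1-yl)cyclopentan-1-one | CC(C)(C)[Si](C)(C)OC/C=C(\C)[C@@H]1[C@@H](O[Si](C)(C)C(C)(C)C)CC(=O)[C@H]1CC=C(C)C | intermediate
11 | (4R,5S)-4-[(E)-4-hydroxybut-2-en-2-yl]-5-(3-methylbut-2-en-1-yl)cyclopent-2-en-1-one | OC/C=C(\C)[C@@H]1C=CC(=O)[C@H]1CC=C(C)C | intermediate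
12 | (2S,3R)-3-[(E)-4-hydroxybut-2-en-2-yl]-2-(3-methylbut-2-en-1-yl)cyclopentan-1-one | OC/C=C(\C)[C@@H]1CCC(=O)[C@H]1CC=C(C)C | intermediate
13 | (1R,2S,3R)-3-[(E)-4-hydroxybut-2-en-2-yl]-2-(3-methylbut-2-en-1-yl)cyclopentan-1-ol | OC/C=C(\C)[C@@H]1CC[C@@H](O)[C@H]1CC=C(C)C | intermediate
14 | (1R,2S,3R)-3-[(2R,3R)-3-(hydroxymethyl)-2-methyloxiran-2-yl]-2-(3-methylbut-2-en-1-yl)cyclopentan-1-ol | OC[C@H]1O[C@]1(C)[C@@H]2CC[C@@H](O)[C@H]2CC=C(C)C | intermediate
15 | (3S)-3-[(1R,2S,3R)-3-hydroxy-2-(3-methylbut-2-en-1-yl)cyclopentyl]butane-1,3-diol | OCC[C@](C)(O)[C@@H]1CC[C@@H](O)[C@H]1CC=C(C)C | intermediate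
16 | (3S)-1,3-bis(triethylsilyloxy)-3-[(1R,2S,3R)-2-(3-methylbut-2-en-1-yl)-3-(triethylsilyloxy)cyclopentyl]butane | CC[Si](CC)(CC)OCC[C@](C)(O[Si](CC)(CC)CC)[C@@H]1CC[C@@H](O[Si](CC)(CC)CC)[C@H]1CC=C(C)C | intermediate
17 | dimethyl(alkoxy)sulfonium chloride of the primary oxygen of 16 (primary silyl group exchanged) | C[S+](C)OCC[C@](C)(O[Si](CC)(CC)CC)[C@@H]1CC[C@@H](O[Si](CC)(CC)CC)[C@H]1CC=C(C)C.[Cl-] | intermediate
18 | (3S)-3-[(1R,2S,3R)-2-(3-methylbut-2-en-1-yl)-3-(triethylsilyloxy)cyclopentyl]-3-(triethylsilyloxy)butanal | O=CC[C@](C)(O[Si](CC)(CC)CC)[C@@H]1CC[C@@H](O[Si](CC)(CC)CC)[C@H]1CC=C(C)C | intermediate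
19 | 4α,10β-bis(triethylsilyloxy)-15-nor-1αH,5βH,7αH-guai-11-en-8α-ol (trans-fused, 7β-isopropenyl) | O[C@H]1C[C@](C)(O[Si](CC)(CC)CC)[C@@H]2CC[C@@H](O[Si](CC)(CC)CC)[C@H]2C[C@@H]1C(C)=C | intermediate
20 | 4α,10β-bis(triethylsilyloxy)-15-nor-1αH,5βH,7αH-guaian-8α-ol | O[C@H]1C[C@](C)(O[Si](CC)(CC)CC)[C@@H]2CC[C@@H](O[Si](CC)(CC)CC)[C@H]2C[C@@H]1C(C)C | intermediate
21 | 4α,10β-bis(triethylsilyloxy)-15-nor-1αH,5βH,7αH-guaian-8-one | O=C1C[C@](C)(O[Si](CC)(CC)CC)[C@@H]2CC[C@@H](O[Si](CC)(CC)CC)[C@H]2C[C@@H]1C(C)C | intermediate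
22 | 4α,10β-bis(triethylsilyloxy)-15-nor-1αH,5βH,7αH-guaian-8β-ol | O[C@@H]1C[C@](C)(O[Si](CC)(CC)CC)[C@@H]2CC[C@@H](O[Si](CC)(CC)CC)[C@H]2C[C@@H]1C(C)C | intermediate
23 | 3,4-dimethoxybenzoyl chloride | COc1ccc(C(Cl)=O)cc1OC | starting material
24 | 4α,10β-bis(triethylsilyloxy)-15-nor-1αH,5βH,7αH-guaian-8β-yl 3,4-dimethoxybenzoate | COc1ccc(C(=O)O[C@@H]2C[C@](C)(O[Si](CC)(CC)CC)[C@@H]3CC[C@@H](O[Si](CC)(CC)CC)[C@H]3C[C@@H]2C(C)C)cc1OC | intermediate
25 | 4α-hydroxy-10β-(triethylsilyloxy)-15-nor-1αH,5βH,7αH-guaian-8β-yl 3,4-dimethoxybenzoate | COc1ccc(C(=O)O[C@@H]2C[C@](C)(O[Si](CC)(CC)CC)[C@@H]3CC[C@@H](O)[C@H]3C[C@@H]2C(C)C)cc1OC | intermediate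
26 | 4-oxo-10β-(triethylsilyloxy)-15-nor-1αH,5βH,7αH-guaian-8β-yl 3,4-dimethoxybenzoate | COc1ccc(C(=O)O[C@@H]2C[C@](C)(O[Si](CC)(CC)CC)[C@@H]3CCC(=O)[C@H]3C[C@@H]2C(C)C)cc1OC | intermediate
27 | potassium enolate of 26 across C3–C4 | COc1ccc(C(=O)O[C@@H]2C[C@](C)(O[Si](CC)(CC)CC)[C@@H]3CC=C([O-])[C@H]3C[C@@H]2C(C)C)cc1OC.[K+] | intermediate
28 | 10β-(triethylsilyloxy)-4-(trifluoromethylsulfonyloxy)-15-nor-1αH,5βH,7αH-guai-3-en-8β-yl 3,4-dimethoxybenzoate | COc1ccc(C(=O)O[C@@H]2C[C@](C)(O[Si](CC)(CC)CC)[C@@H]3CC=C(OS(=O)(=O)C(F)(F)F)[C@H]3C[C@@H]2C(C)C)cc1OC | intermediate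
29 | 10β-(triethylsilyloxy)-1αH,5βH,7αH-guai-3-en-8β-yl 3,4-dimethoxybenzoate | COc1ccc(C(=O)O[C@@H]2C[C@](C)(O[Si](CC)(CC)CC)[C@@H]3CC=C(C)[C@H]3C[C@@H]2C(C)C)cc1OC | intermediate
30 | 3α,4α-epoxy-10β-(triethylsilyloxy)-1αH,5βH,7αH-guaian-8β-yl 3,4-dimethoxybenzoate | COc1ccc(C(=O)O[C@@H]2C[C@](C)(O[Si](CC)(CC)CC)[C@@H]3C[C@H]4O[C@@]4(C)[C@H]3C[C@@H]2C(C)C)cc1OC | intermediate
31 | 3α,4α-epoxy-10β-hydroxy-1αH,5βH,7αH-guaian-8β-yl 3,4-dimethoxybenzoate (CNP0304846.1) | COc1ccc(C(=O)O[C@@H]2C[C@](C)(O)[C@@H]3C[C@H]4O[C@@]4(C)[C@H]3C[C@@H]2C(C)C)cc1OC | target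

**Step count and risks**

Total step count: 21. Longest linear sequence: 21 steps (1 → 31 through iodide 4); 19 steps counted from enone 5.

The three steps most likely to fail:

1. Step 11 (ene closure of ring B). The flexible seven-membered transition state may discriminate poorly between the two faces of the alkene, so that the C7 epimer or a mixture forms. Fallback, setting out from 18 and returning at 21: the cyclisation product with 7α-isopropenyl and 8β-hydroxyl, the 7-epi alcohol F1, would be hydrogenated over PtO2 to the 7-epi isopropyl alcohol F2 and oxidised with Dess–Martin periodinane to the 7-epi ketone F3. Equilibration of the α-stereocentre with DBU in toluene (or NaOMe in MeOH) should then move the isopropyl group into the equatorial β-position and give ketone 21, so C7 is set under thermodynamic instead of kinetic control.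

2. Step 20 (epoxidation). Peracid delivery may be poorly face-selective, or may favour the β-face of the cyclopentene. Fallback, setting out from 29 and returning at 30: NBS in aqueous THF at 0 °C should form the bromonium ion on the face the peracid prefers, and water opens it anti at the tertiary C4 to give the 3β-bromo-4α-hydroxy compound F4. DBU in CH2Cl2 (or Ag2O) then closes the epoxide by intramolecular SN2 at C3, placing oxygen on the α-face, opposite to direct epoxidation.

3. Step 14 (reduction at C8). Hydride delivery to the conformationally mobile cycloheptanone may be poorly face-selective and regenerate the 8α-alcohol. Fallback, setting out from 20 and returning at 22: Mitsunobu inversion of the 8α-alcohol with 4-nitrobenzoic acid, PPh3 and diisopropyl azodicarboxylate in toluene should give the inverted 8β 4-nitrobenzoate F5, and K2CO3 in MeOH releases 22, so that C8 is set by SN2 displacement instead of carbonyl reduction.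

**Further compounds**

F1 | step 11 | 4α,10β-bis(triethylsilyloxy)-15-nor-1αH,5βH,7βH-guai-11-en-8β-ol (C7 epimer of 19 with trans 8-hydroxyl) | O[C@@H]1C[C@](C)(O[Si](CC)(CC)CC)[C@@H]2CC[C@@H](O[Si](CC)(CC)CC)[C@H]2C[C@H]1C(C)=C
F2 | step 11 | 4α,10β-bis(triethylsilyloxy)-15-nor-1αH,5βH,7βH-guaian-8β-ol | O[C@@H]1C[C@](C)(O[Si](CC)(CC)CC)[C@@H]2CC[C@@H](O[Si](CC)(CC)CC)[C@H]2C[C@H]1C(C)C
F3 | step 11 | 4α,10β-bis(triethylsilyloxy)-15-nor-1αH,5βH,7βH-guaian-8-one (C7 epimer of 21) | O=C1C[C@](C)(O[Si](CC)(CC)CC)[C@@H]2CC[C@@H](O[Si](CC)(CC)CC)[C@H]2C[C@H]1C(C)C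
F4 | step 20 | 3β-bromo-4α-hydroxy-10β-(triethylsilyloxy)-1αH,5βH,7αH-guaian-8β-yl 3,4-dimethoxybenzoate | COc1ccc(C(=O)O[C@@H]2C[C@](C)(O[Si](CC)(CC)CC)[C@@H]3C[C@H](Br)[C@@](C)(O)[C@H]3C[C@@H]2C(C)C)cc1OC
F5 | step 14 | 4α,10β-bis(triethylsilyloxy)-15-nor-1αH,5βH,7αH-guaian-8β-yl 4-nitrobenzoate | O=C(O[C@@H]1C[C@](C)(O[Si](CC)(CC)CC)[C@@H]2CC[C@@H](O[Si](CC)(CC)CC)[C@H]2C[C@@H]1C(C)C)c1ccc(cc1)[N+](=O)[O-]
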